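**Retrosynthetic overview**

1. The target is released from its C-5 methyl enol ether 23 (target chromene numbering) by hydrolysis of the vinylogous ester; 23 is made in one flask from the flat aryl lactone 20.
2. Key disconnections in that flask: the C-6–prenyl bond (Pd-catalysed asymmetric dearomative allylic alkylation) and the O-1–C-2 bond of the dihydropyranone (oxa-Michael addition after hydroxide opens the lactone).
3. Enabling feature: O-1 sits on C-8a, next to C-8 which carries the CH(Pr)CH2CO2H chain, so O-1 and the acid carbonyl can be stored as a six-membered aryl lactone (the 4-propyl-3,4-dihydrocoumarin ring of 20). The same O-1 is 1,5 to the β-carbon of the 3-methylbut-2-enoyl group on C-4a, and the only other oxygen beside that acyl carbon (on C-5) is kept as OMe, so lactone opening can close the dihydropyranone only one way.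
4. 20 is the Negishi union of cyclobutylmethyl iodide 13 with bromo enone lactone 18; 18 comes from commercial 5,7-dihydroxy-4-propylcoumarin by 7-O-methylation, CuH conjugate reduction, ortho-bromination and para-acylation.
5. Ring order: cyclobutane first (epoxynitrile 4-exo closure on a resolved epoxide, step 5); the six-membered carbocycle and the temporary lactone come from the coumarin; the dihydropyranone is closed last (step 15).

Key step: step 15

Remark: in the catalyst-controlled steps 4 and 11 the catalyst antipode written is the one expected to give the configuration shown; if the sense of induction proves opposite, the mirror-image catalyst is used with no other change.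

**Route**

Step 1
Reactants: 1 ethyl 2-cyano-3-methylbut-2-enoate
Product: 2 ethyl 2-cyano-3,3-dimethylhex-5-enoate
Conditions: CH2=CHCH2MgBr (1.2 equiv), THF, −78 → 0 °C; 1 M HCl
Reagents that add atoms: allylmagnesium bromide, C=CC[Mg]Br
Why: Conjugate (1,4) addition of the allyl Grignard reagent to a doubly activated alkylidene cyanoacetate builds the quaternary carbon; the new C-2 centre is racemic and is removed in step 2.

Step 2
Reactants: 2 ethyl 2-cyano-3,3-dimethylhex-5-enoate
Product: 3 3,3-dimethylhex-5-enenitrile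
Conditions: LiCl, H2O, DMSO, 150 °C
Reagents that add atoms: none
Why: Krapcho dealkoxycarbonylation of an α-cyano ester (chloride attack on the ethyl group, loss of CO2, protonation) leaves nitrile and terminal alkene untouched.

Step 3
Reactants: 3 3,3-dimethylhex-5-enenitrile
Product: 4 3,3-dimethyl-4-(oxiran-2-yl)butanenitrile (racemic)
Conditions: mCPBA, CH2Cl2, 0 °C → rt
Reagents that add atoms: 3-chloroperoxybenzoic acid, OOC(=O)c1cccc(Cl)c1
Why: Prilezhaev epoxidation of the only alkene; the oxirane carbon forms racemic and is resolved in step 4.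

Step 4
Reactants: 4 3,3-dimethyl-4-(oxiran-2-yl)butanenitrile (racemic)
Product: 5 3,3-dimethyl-4-[(2R)-oxiran-2-yl]butanenitrile
Conditions: (R,R)-(salen)Co(OAc) (0.5 mol%; salen = N,N'-bis(3,5-di-tert-butylsalicylidene)cyclohexane-1,2-diamine dianion), H2O (0.55 equiv), THF, 0 °C → rt; distillation from the diol
Reagents that add atoms: none
Why: Jacobsen hydrolytic kinetic resolution, in which the chiral cobalt salen complex hydrolyses the (S)-epoxide selectively, so the unreacted (R)-epoxide should be recovered in high enantiomeric purity (catalyst control).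

Step 5
Reactants: 5 3,3-dimethyl-4-[(2R)-oxiran-2-yl]butanenitrile
Product: 7 (1RS,4R)-4-({[tert-butyl(dimethyl)silyl]oxy}methyl)-2,2-dimethylcyclobutane-1-carbonitrile, via sodium alkoxide 6 (not isolated)
Conditions: NaN(SiMe3)2 (1.05 equiv), toluene, 0 °C → rt; then t-BuMe2SiCl, rt
Reagents that add atoms: tert-butyldimethylsilyl chloride, CC(C)(C)[Si](C)(C)Cl
Why: Stork epoxynitrile cyclisation, in which the α-cyano carbanion opens the oxirane in the 4-exo-tet mode because collinear backside attack is possible only at the proximal carbon (helped by the gem-dimethyl group); SN2 inversion there fixes the CH2O-bearing ring carbon as R, the nitrile-bearing carbon forms as an epimer mixture that is corrected in step 6, and the alkoxide is silylated in the flask.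

Step 6
Reactants: 7 (1RS,4R)-4-({[tert-butyl(dimethyl)silyl]oxy}methyl)-2,2-dimethylcyclobutane-1-carbonitrile
Product: 10 1-[(1S,4R)-4-({[tert-butyl(dimethyl)silyl]oxy}methyl)-2,2-dimethylcyclobutyl]ethan-1-one, via lithium ketimide 8 (not isolated), via ketone epimer mixture 9 (not isolated)
Conditions: MeLi, Et2O, −20 → 0 °C; sat. aq. NH4Cl, rt; then NaOMe (0.2 equiv), MeOH, rt
Reagents that add atoms: methyllithium, [Li]C; water, O
Why: Addition of MeLi to the nitrile gives the N-lithio ketimine, which is hydrolysed to the methyl ketone; methoxide then equilibrates the enolisable α-centre to the more stable trans (1S) arrangement relative to the fixed CH2OSi-bearing carbon (thermodynamic control).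

Step 7
Reactants: 10 1-[(1S,4R)-4-({[tert-butyl(dimethyl)silyl]oxy}methyl)-2,2-dimethylcyclobutyl]ethan-1-one
Product: 11 tert-butyl{[(1R,2R)-3,3-dimethyl-2-(prop-1-en-2-yl)cyclobutyl]methoxy}dimethylsilane
Conditions: Ph3PCH3Br, KOtBu, THF, 0 → 50 °C
Reagents that add atoms: methyltriphenylphosphonium bromide, C[P+](c1ccccc1)(c1ccccc1)c1ccccc1.[Br-]
Why: Wittig methylenation of the methyl ketone gives the isopropenyl group; the α-centre is already in its thermodynamic trans configuration, so the basic ylide cannot erode it.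

Step 8
Reactants: 11 tert-butyl{[(1R,2R)-3,3-dimethyl-2-(prop-1-en-2-yl)cyclobutyl]methoxy}dimethylsilane
Product: 12 [(1R,2R)-3,3-dimethyl-2-(prop-1-en-2-yl)cyclobutyl]methanol
Conditions: Bu4NF, THF, rt
Reagents that add atoms: none
Why: Fluoride cleaves the Si–O bond of the primary silyl ether and leaves the alkene and both ring stereocentres untouched.

Step 9
Reactants: 12 [(1R,2R)-3,3-dimethyl-2-(prop-1-en-2-yl)cyclobutyl]methanol
Product: 13 (2R,3R)-3-(iodomethyl)-1,1-dimethyl-2-(prop-1-en-2-yl)cyclobutane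
Conditions: I2, PPh3, imidazole, CH2Cl2, 0 °C → rt
Reagents that add atoms: iodine, II
Why: Appel-type iodination replaces the primary hydroxyl by SN2 displacement at CH2 under neutral conditions, so neither ring stereocentre nor the acid-sensitive isopropenylcyclobutane is affected.

Step 10
Reactants: 14 5,7-dihydroxy-4-propyl-2H-chromen-2-one
Product: 15 5-hydroxy-7-methoxy-4-propyl-2H-chromen-2-one
Conditions: MeI (1.05 equiv), K2CO3, acetone, rt
Reagents that add atoms: iodomethane, CI
Why: Williamson O-methylation with one equivalent of MeI should select the 7-OH, the more acidic and less hindered hydroxyl (the 5-OH is peri to the propyl group).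

Step 11
Reactants: 15 5-hydroxy-7-methoxy-4-propyl-2H-chromen-2-one
Product: 16 (4R)-5-hydroxy-7-methoxy-4-propyl-3,4-dihydro-2H-chromen-2-one
Conditions: Cu(OAc)2·H2O (3 mol%), (S)-DTBM-SEGPHOS (3 mol%), (EtO)2MeSiH, t-BuOH, toluene, rt; aq. NH4F
Reagents that add atoms: none
Why: Copper hydride-catalysed asymmetric conjugate reduction of a β,β-disubstituted unsaturated lactone, in which hydride is delivered to C-4 on the face chosen by the chiral bisphosphine (catalyst control) to set the (4R) centre, and t-BuOH protonates the copper enolate.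

Step 12
Reactants: 16 (4R)-5-hydroxy-7-methoxy-4-propyl-3,4-dihydro-2H-chromen-2-one
Product: 17 (4R)-6-bromo-5-hydroxy-7-methoxy-4-propyl-3,4-dihydro-2H-chromen-2-one
Conditions: NBS (1.0 equiv), i-Pr2NH (10 mol%), CH2Cl2, 0 °C
Reagents that add atoms: N-bromosuccinimide, BrN1C(=O)CCC1=O
Why: Amine-catalysed NBS bromination of a phenol is ortho-selective (the N-bromoamine is delivered through hydrogen bonding to the OH), so bromine should enter C-6, the only free ortho position.

Step 13
Reactants: 17 (4R)-6-bromo-5-hydroxy-7-methoxy-4-propyl-3,4-dihydro-2H-chromen-2-one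
Product: 18 (4R)-6-bromo-5-hydroxy-7-methoxy-8-(3-methylbut-2-enoyl)-4-propyl-3,4-dihydro-2H-chromen-2-one
Conditions: 3-methylbut-2-enoyl chloride, AlCl3 (2.2 equiv), CH2Cl2/MeNO2, −10 → 0 °C; cold 1 M HCl
Reagents that add atoms: 3-methylbut-2-enoyl chloride, CC(C)=CC(=O)Cl
Why: Friedel–Crafts acylation, in which C-8 (para to the aluminium phenoxide) is the only free ring position once C-6 is blocked, and the new enone cannot cyclise because its two flanking oxygens are a methyl ether and the lactone oxygen.

Step 14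
Reactants: 13 (2R,3R)-3-(iodomethyl)-1,1-dimethyl-2-(prop-1-en-2-yl)cyclobutane; 18 (4R)-6-bromo-5-hydroxy-7-methoxy-8-(3-methylbut-2-enoyl)-4-propyl-3,4-dihydro-2H-chromen-2-one
Product: 20 (4R)-6-{[(1S,2R)-3,3-dimethyl-2-(prop-1-en-2-yl)cyclobutyl]methyl}-5-hydroxy-7-methoxy-8-(3-methylbut-2-enoyl)-4-propyl-3,4-dihydro-2H-chromen-2-one, via alkylzinc iodide 19 (not isolated)
Conditions: (a) 13, Zn dust, LiCl, THF, 40 °C; (b) 18, Pd(OAc)2 (3 mol%), SPhos (6 mol%), THF, rt → 50 °C, slow addition of the zinc reagent (1.8 equiv)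
Reagents that add atoms: none
Why: Negishi sp3–sp2 cross-coupling of a primary alkylzinc iodide (LiCl-assisted zinc insertion) with the aryl bromide using a catalyst system known to couple faster than the zinc reagent is protonated by a free phenol; enone, lactone and both ring stereocentres are untouched, and the change of descriptor at the ring carbon (R to S) is a priority effect only.

Step 15
Reactants: 20 (4R)-6-{[(1S,2R)-3,3-dimethyl-2-(prop-1-en-2-yl)cyclobutyl]methyl}-5-hydroxy-7-methoxy-8-(3-methylbut-2-enoyl)-4-propyl-3,4-dihydro-2H-chromen-2-one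
Product: 23 (3R)-3-[(6R)-6-{[(1S,2R)-3,3-dimethyl-2-(prop-1-en-2-yl)cyclobutyl]methyl}-5-methoxy-2,2-dimethyl-6-(3-methylbut-2-en-1-yl)-4,7-dioxo-3,4,6,7-tetrahydro-2H-chromen-8-yl]hexanoic acid, via dienone lactone 21 (not isolated), via seco enolate 22 (not isolated)
Conditions: (a) Pd2(dba)3·CHCl3 (2.5 mol%), DACH-phenyl Trost ligand (7.5 mol%; whichever enantiomer delivers 6R), prenyl acetate (1.05 equiv), Et3N (1.2 equiv), CH2Cl2, 0 °C → rt, until the acetate is consumed; (b) LiOH (4 equiv), THF/H2O, 0 °C → rt; cold 1 M HCl to pH 3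
Reagents that add atoms: 3-methylbut-2-en-1-yl acetate (prenyl acetate), CC(C)=CCOC(C)=O; lithium hydroxide, [Li+].[OH-]
Why: Stage (a) is a Tsuji–Trost asymmetric allylic alkylation run as a dearomatisation: the triethylammonium phenoxide of 20 (acidified by the para enone) attacks the CH2 terminus of the π-prenyl palladium cation through C-6, the only ortho or para carbon that is neither part of the lactone ring nor acylated, and gives the blocked cyclohexa-2,4-dienone 21. In stage (b) hydroxide cleaves the enol lactone of 21 (a vinylogous anhydride) and the vinylogous carboxylate oxygen so released adds to the β-carbon of the 3-methylbut-2-enoyl group, an oxa-Michael addition of the 2'-hydroxychalcone-to-flavanone type. The dihydropyranone is the only ring closed; it closes 6-endo-trig by O–C bond formation and no stereocentre is created in it. The new quaternary centre C-6 is set in stage (a) by the chiral pocket of the Trost ligand on palladium (catalyst control, since the existing stereocentres are remote), the ligand antipode being chosen to give R. The step needs C- over O-allylation, linear over branched prenyl transfer and ring closure through the oxygen next to the hexanoate-bearing carbon: O-prenyl ethers re-ionise under zerovalent palladium and funnel to the C-alkylated dienone, the hindered nucleophile attacks the unsubstituted allyl terminus, and the closure is one-way because the other oxygen beside the acyl carbon is a methyl ether while the cyclising oxygen becomes free only when the lactone is opened. Telescoping avoids isolating 21, which could revert to an aryl ether by a retro-Claisen shift on standing.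

Step 16
Reactants: 23 (3R)-3-[(6R)-6-{[(1S,2R)-3,3-dimethyl-2-(prop-1-en-2-yl)cyclobutyl]methyl}-5-methoxy-2,2-dimethyl-6-(3-methylbut-2-en-1-yl)-4,7-dioxo-3,4,6,7-tetrahydro-2H-chromen-8-yl]hexanoic acid
Product: 24 (3R)-3-[(6R)-6-{[(1S,2R)-3,3-dimethyl-2-(prop-1-en-2-yl)cyclobutyl]methyl}-5-hydroxy-2,2-dimethyl-6-(3-methylbut-2-en-1-yl)-4,7-dioxo-3,4,6,7-tetrahydro-2H-chromen-8-yl]hexanoic acid
Conditions: LiOH (5 equiv), 1,4-dioxane/H2O, 90 °C; cold 1 M HCl to pH 3
Reagents that add atoms: lithium hydroxide, [Li+].[OH-]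
Why: Hydroxide addition–elimination at the vinylogous methyl ester carbon C-5 (the usual last step for O-methylated dearomatised acylphloroglucinols) releases the enol; methoxide is a better leaving group than the tertiary ring alkoxide, and the resulting enolate no longer enolises at C-3, so the dihydropyranone should not reopen.

**Compound list**

1 | ethyl 2-cyano-3-methylbut-2-enoate | CCOC(=O)C(C#N)=C(C)C | starting material
2 | ethyl 2-cyano-3,3-dimethylhex-5-enoate (racemic at C-2) | CCOC(=O)C(C#N)C(C)(C)CC=C | intermediate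
3 | 3,3-dimethylhex-5-enenitrile | N#CCC(C)(C)CC=C | intermediate
4 | 3,3-dimethyl-4-(oxiran-2-yl)butanenitrile (racemic) | N#CCC(C)(C)CC1CO1 | intermediate
5 | 3,3-dimethyl-4-[(2R)-oxiran-2-yl]butanenitrile | N#CCC(C)(C)C[C@@H]1CO1 | intermediate
6 | sodium [(1R)-2-cyano-3,3-dimethylcyclobutyl]methanolate, mixture of epimers at the nitrile carbon (not isolated) | N#CC1[C@H](C[O-])CC1(C)C.[Na+] | intermediate
7 | (1RS,4R)-4-({[tert-butyl(dimethyl)silyl]oxy}methyl)-2,2-dimethylcyclobutane-1-carbonitrile, mixture of epimers at C-1 | N#CC1[C@H](CO[Si](C)(C)C(C)(C)C)CC1(C)C | intermediate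
8 | lithium 1-[(4R)-4-({[tert-butyl(dimethyl)silyl]oxy}methyl)-2,2-dimethylcyclobutyl]ethan-1-iminide, C-1 epimers (not isolated) | [Li+].CC(=[N-])C1[C@H](CO[Si](C)(C)C(C)(C)C)CC1(C)C | intermediate
9 | 1-[(1RS,4R)-4-({[tert-butyl(dimethyl)silyl]oxy}methyl)-2,2-dimethylcyclobutyl]ethan-1-one, cis/trans mixture (not isolated) | CC(=O)C1[C@H](CO[Si](C)(C)C(C)(C)C)CC1(C)C | intermediate
10 | 1-[(1S,4R)-4-({[tert-butyl(dimethyl)silyl]oxy}methyl)-2,2-dimethylcyclobutyl]ethan-1-one (acetyl and CH2OSi trans) | CC(=O)[C@H]1[C@H](CO[Si](C)(C)C(C)(C)C)CC1(C)C | intermediate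
11 | tert-butyl{[(1R,2R)-3,3-dimethyl-2-(prop-1-en-2-yl)cyclobutyl]methoxy}dimethylsilane (trans) | C=C(C)[C@H]1[C@H](CO[Si](C)(C)C(C)(C)C)CC1(C)C | intermediate
12 | [(1R,2R)-3,3-dimethyl-2-(prop-1-en-2-yl)cyclobutyl]methanol (trans) | C=C(C)[C@H]1[C@H](CO)CC1(C)C | intermediate
13 | (2R,3R)-3-(iodomethyl)-1,1-dimethyl-2-(prop-1-en-2-yl)cyclobutane (trans) | C=C(C)[C@H]1[C@H](CI)CC1(C)C | intermediate
14 | 5,7-dihydroxy-4-propyl-2H-chromen-2-one (5,7-dihydroxy-4-propylcoumarin) | O=C1C=C(CCC)c2c(O)cc(O)cc2O1 | starting material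
15 | 5-hydroxy-7-methoxy-4-propyl-2H-chromen-2-one | O=C1C=C(CCC)c2c(O)cc(OC)cc2O1 | intermediate
16 | (4R)-5-hydroxy-7-methoxy-4-propyl-3,4-dihydro-2H-chromen-2-one | O=C1C[C@@H](CCC)c2c(O)cc(OC)cc2O1 | intermediate
17 | (4R)-6-bromo-5-hydroxy-7-methoxy-4-propyl-3,4-dihydro-2H-chromen-2-one | O=C1C[C@@H](CCC)c2c(O)c(Br)c(OC)cc2O1 | intermediate
18 | (4R)-6-bromo-5-hydroxy-7-methoxy-8-(3-methylbut-2-enoyl)-4-propyl-3,4-dihydro-2H-chromen-2-one | O=C1C[C@@H](CCC)c2c(O)c(Br)c(OC)c(C(=O)C=C(C)C)c2O1 | intermediate
19 | {[(1R,2R)-3,3-dimethyl-2-(prop-1-en-2-yl)cyclobutyl]methyl}(iodo)zinc (not isolated) | C=C(C)[C@H]1[C@H](C[Zn]I)CC1(C)C | intermediate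
20 | (4R)-6-{[(1S,2R)-3,3-dimethyl-2-(prop-1-en-2-yl)cyclobutyl]methyl}-5-hydroxy-7-methoxy-8-(3-methylbut-2-enoyl)-4-propyl-3,4-dihydro-2H-chromen-2-one | O=C1C[C@@H](CCC)c2c(O)c(C[C@@H]3CC(C)(C)[C@H]3C(C)=C)c(OC)c(C(=O)C=C(C)C)c2O1 | intermediate
21 | (4R,6R)-6-{[(1S,2R)-3,3-dimethyl-2-(prop-1-en-2-yl)cyclobutyl]methyl}-7-methoxy-8-(3-methylbut-2-enoyl)-6-(3-methylbut-2-en-1-yl)-4-propyl-3,4-dihydro-2H-chromene-2,5(6H)-dione (not isolated) | O=C1C[C@@H](CCC)C2=C(O1)C(C(=O)C=C(C)C)=C(OC)[C@](CC=C(C)C)(C[C@@H]3CC(C)(C)[C@H]3C(C)=C)C2=O | intermediate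
22 | dilithium (3R)-3-[(5R)-5-{[(1S,2R)-3,3-dimethyl-2-(prop-1-en-2-yl)cyclobutyl]methyl}-4-methoxy-3-(3-methylbut-2-enoyl)-5-(3-methylbut-2-en-1-yl)-2-oxido-6-oxocyclohexa-1,3-dien-1-yl]hexanoate (not isolated) | C=C(C)[C@H]1[C@H](C[C@]2(CC=C(C)C)C(=O)C([C@H](CCC)CC(=O)[O-])=C([O-])C(C(=O)C=C(C)C)=C2OC)CC1(C)C.[Li+].[Li+] | intermediate
23 | (3R)-3-[(6R)-6-{[(1S,2R)-3,3-dimethyl-2-(prop-1-en-2-yl)cyclobutyl]methyl}-5-methoxy-2,2-dimethyl-6-(3-methylbut-2-en-1-yl)-4,7-dioxo-3,4,6,7-tetrahydro-2H-chromen-8-yl]hexanoic acid | C=C(C)[C@H]1[C@H](C[C@]2(CC=C(C)C)C(=O)C([C@H](CCC)CC(=O)O)=C3OC(C)(C)CC(=O)C3=C2OC)CC1(C)C | intermediate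
24 | (3R)-3-[(6R)-6-{[(1S,2R)-3,3-dimethyl-2-(prop-1-en-2-yl)cyclobutyl]methyl}-5-hydroxy-2,2-dimethyl-6-(3-methylbut-2-en-1-yl)-4,7-dioxo-3,4,6,7-tetrahydro-2H-chromen-8-yl]hexanoic acid (cyclobutane substituents trans) | C=C(C)[C@H]1[C@H](C[C@]2(CC=C(C)C)C(=O)C([C@H](CCC)CC(=O)O)=C3OC(C)(C)CC(=O)C3=C2O)CC1(C)C | target

**Totals**

Total step count: 16. Longest linear sequence: 12 steps (steps 1–9, 14, 15, 16).

**Steps most likely to fail**

Step 15. What may go wrong: the chiral catalyst may discriminate poorly between the two faces of C-6 (the existing stereocentres are remote), the phenoxide may partition towards O-allylation, and the dienone may undergo a retro-Claisen shift before the hydroxide stage. Fallback: give up catalyst control and separate epimers. Setting out from 20, the lithium phenoxide (LiN(SiMe3)2, toluene, 0 °C) is C-alkylated with prenyl bromide (ortho C-alkylation of a tight lithium phenoxide ion pair) to give 21 together with its C-6 epimer, (4R,6S)-6-{[(1S,2R)-3,3-dimethyl-2-(prop-1-en-2-yl)cyclobutyl]methyl}-7-methoxy-8-(3-methylbut-2-enoyl)-6-(3-methylbut-2-en-1-yl)-4-propyl-3,4-dihydro-2H-chromene-2,5(6H)-dione F1. The mixture is treated with LiOH in THF/H2O as in stage (b), which should give 23 and its epimer, (3R)-3-[(6S)-6-{[(1S,2R)-3,3-dimethyl-2-(prop-1-en-2-yl)cyclobutyl]methyl}-5-methoxy-2,2-dimethyl-6-(3-methylbut-2-en-1-yl)-4,7-dioxo-3,4,6,7-tetrahydro-2H-chromen-8-yl]hexanoic acid F2. These are diastereomers and are separated by chromatography; the route is rejoined at 23.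

Step 14. What may go wrong: the alkylzinc may be protonated by the free phenol faster than it transmetalates at the doubly ortho-substituted bromide, and β-hydride elimination from the alkylpalladium may give isomerised by-products. Fallback: nickel-catalysed reductive cross-electrophile coupling. Setting out from 13 and 18, the two halides are coupled directly (NiBr2·glyme, 4,4'-di-tert-butyl-2,2'-bipyridine, Zn dust, NaI, N,N-dimethylacetamide, 40 °C); the alkyl partner is engaged as a radical and no basic alkylmetal accumulates. The route is rejoined at 20 and no new compound is made (F0).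

Step 13. What may go wrong: the Lewis acid may cleave the methyl ether next to the new ketone, after which the freed hydroxyl would close a pyranone the wrong way, and bromine may migrate under the acidic conditions. Fallback: build the enone in oxidation-state steps without a strong Lewis acid. Setting out from 17, Vilsmeier–Haack formylation (POCl3, DMF, 0 °C → rt; aq. NaOAc) at the only free position should give (4R)-6-bromo-5-hydroxy-7-methoxy-2-oxo-4-propyl-3,4-dihydro-2H-chromene-8-carbaldehyde F3. Nozaki–Hiyama–Kishi addition of 1-bromo-2-methylprop-1-ene (CrCl2, NiCl2 cat., DMF, rt) should give (4R)-6-bromo-5-hydroxy-8-(1-hydroxy-3-methylbut-2-en-1-yl)-7-methoxy-4-propyl-3,4-dihydro-2H-chromen-2-one F4 (carbinol epimers). Oxidation with MnO2 (CH2Cl2, rt) returns the route to 18.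

Further compounds
F1 | step 15 | (4R,6S)-6-{[(1S,2R)-3,3-dimethyl-2-(prop-1-en-2-yl)cyclobutyl]methyl}-7-methoxy-8-(3-methylbut-2-enoyl)-6-(3-methylbut-2-en-1-yl)-4-propyl-3,4-dihydro-2H-chromene-2,5(6H)-dione | O=C1C[C@@H](CCC)C2=C(O1)C(C(=O)C=C(C)C)=C(OC)[C@@](CC=C(C)C)(C[C@@H]3CC(C)(C)[C@H]3C(C)=C)C2=O
F2 | step 15 | (3R)-3-[(6S)-6-{[(1S,2R)-3,3-dimethyl-2-(prop-1-en-2-yl)cyclobutyl]methyl}-5-methoxy-2,2-dimethyl-6-(3-methylbut-2-en-1-yl)-4,7-dioxo-3,4,6,7-tetrahydro-2H-chromen-8-yl]hexanoic acid | C=C(C)[C@H]1[C@H](C[C@@]2(CC=C(C)C)C(=O)C([C@H](CCC)CC(=O)O)=C3OC(C)(C)CC(=O)C3=C2OC)CC1(C)C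
F0 | step 14 | none | none
F3 | step 13 | (4R)-6-bromo-5-hydroxy-7-methoxy-2-oxo-4-propyl-3,4-dihydro-2H-chromene-8-carbaldehyde | O=C1C[C@@H](CCC)c2c(O)c(Br)c(OC)c(C=O)c2O1
F4 | step 13 | (4R)-6-bromo-5-hydroxy-8-(1-hydroxy-3-methylbut-2-en-1-yl)-7-methoxy-4-propyl-3,4-dihydro-2H-chromen-2-one (carbinol epimers) | O=C1C[C@@H](CCC)c2c(O)c(Br)c(OC)c(C(O)C=C(C)C)c2O1
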